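## The problem

Compound 22 has no ring apart from its two benzene rings. It is a three-carbon 1,3-dioxygenated chain: the C1 oxygen is acylated by a (Z)-2-(hydroxymethyl)but-2-enoyl group, the C3 carbinol carries a 4-methoxyphenyl ring, and the C2 methine carries an (E)-3-(3,4-dimethoxyphenyl)allyl branch. The two adjacent stereocentres (2S,3S) must therefore be set on an open chain. The carbinol can be made by a catalyst from a prochiral aldehyde; the methine has no heteroatom of its own, so the carbinol is the only handle for controlling it. The methine bears two CH2 arms, one oxygenated and one allylic, and these must stay distinguishable at every stage, as must the primary and secondary hydroxyls at the acylation.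

Several groups are fragile:
- The 4-methoxybenzylic alcohol ionises in acid, with epimerisation or elimination.
- The electron-rich E styrene cannot meet a hydrogenation catalyst, strong acid or oxidants.
- The acrylate has its methyl cis to the carbonyl, the less stable geometry, and isomerises under nucleophilic or basic catalysis.
- The primary ester lies 1,3 to a free secondary hydroxyl, so base invites acyl migration.

The enabling feature is the four-carbon run acyloxymethyl carbon, methine, allylic CH2, first styrene carbon, with oxygen or an oxygen-derived function at both ends. This run is a masked 3-substituted furan. Oxidation gives the butenolide 7, whose ring alkene is allylic to the carbinol hydroxyl, so a hydroxyl-directed hydrogenation can set the methine configuration.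

## Retrosynthesis

**Ester C–O bond.** Target 22 is cut at the acyl–oxygen bond, through its silyl ether 21, into diol 14 and the protected acid 20. The acyl unit is the most fragile part of the molecule, so it enters last. What remains, 14, is a robust 1,3-diol that holds the whole stereochemical problem. The forward reaction must acylate the primary hydroxyl only, keep the Z geometry of the acid, and allow a desilylation mild enough for the benzylic alcohol and the ester.

**Carboxyl C–C bond of the acid.** Acid 20 is cut between the alkene carbon and the carboxyl carbon, leading to alkenyl iodide 18, then alcohol 17, iodoenal 16 and crotonaldehyde 15. Carbonyl olefination or allylic transposition routes to 2-(hydroxymethyl)but-2-enoates favour the geometry with methyl trans to the carboxyl group. The iodide route instead fixes the geometry at 16, where methyl trans to formyl (inherited from 15) is the stable arrangement. Iodine is later exchanged for carboxyl with retention, which places methyl cis to the carboxyl as required.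

**Styrene C=C bond.** Diol 14 is cut at the alkene into lactol 9 and the benzylic phosphonate 12, which comes from chloride 11 and veratryl alcohol 10. A phosphonate olefination gives the E alkene directly, whereas a late cross-coupling would need a separate geometric control. The aldehyde carbon is the lactol carbon, so the oxymethyl arm stays tied up in the ring until the olefination releases it as the primary alcohol. The precursor is nine heavy atoms smaller and has no styrene. The forward reaction must open a lactol that carries a free secondary hydroxyl.

**Oxidation-level adjustment.** Lactol 9 comes from lactone 8 by partial reduction. The lactone keeps the two chain ends distinct: its carbonyl carbon becomes the styrene carbon and its CH2–O carbon becomes the acyloxymethyl group.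

**Two C–H bonds (key disconnection).** Lactone 8 is traced back to butenolide 7 by removing the hydrogens at C3 and C4. The methine stereocentre becomes a trigonal carbon allylic to the carbinol, so no new carbon–carbon bond is needed and the existing stereocentre does the work. An aldol-type or conjugate-addition construction of the same centre would need a second stereochemical controller. The forward hydrogenation must add to one face of the ring alkene, chosen by the hydroxyl.

**Butenolide to furan.** Butenolide 7 comes from hydroxybutenolide 6 by reduction, and 6 from the 3-substituted furan 4 by photooxygenation through endoperoxide 5. The aromatic ring carries the four-carbon chain with both terminal oxygens latent. The forward reaction must place the carbonyl at the furan carbon remote from the substituent.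

**Aryl–carbinol C–C bond.** Furyl carbinol 4 is cut into furan-3-carbaldehyde 1 and boronic acid 2, joined through the arylzinc 3. This is the only step in which a catalyst creates absolute configuration; every later stereochemical event is relayed from this carbinol.

## Roads not taken

**Alternative 1:** The cut removes the methine–oxymethyl C–C bond and the benzylic C–O bond together. In the forward direction the skipped diene 1-methoxy-4-[(1E)-penta-1,4-dien-1-yl]benzene A2 would react with two one-carbon aldehyde units under a confined chiral Brønsted acid, in a catalytic asymmetric Prins reaction, to give the trans dioxane (4S,5S)-4-(4-methoxyphenyl)-5-(prop-2-en-1-yl)-1,3-dioxane A1.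
- Merits: both stereocentres, one C–C bond and the benzylic C–O bond arise in a single catalytic step from an achiral hydrocarbon. It is the shortest conceivable entry to the stereodiad.
- Weak points: the substrate is a 1,2-disubstituted, strongly electron-rich styrene, so the benzylic cation is long-lived and both trans/cis and enantiomeric control are least secure. The skipped diene can slip into conjugation under acid. Unmasking the formaldehyde acetal of A1 needs acid strong enough to ionise the 4-methoxybenzylic C–O bond, which risks the carbinol centre. The aryl styrene must still be added afterwards by metathesis.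
- Comparison: this road would reach diol 14 in fewer steps than the chosen plan and with one catalyst. The chosen plan offers in return stereo-defining steps with close precedent for exactly these functional groups, and a benzylic alcohol that never meets acid.

**Alternative 2:** The cut is the aryl–carbinol bond. A malonate-derived 2-substituted propane-1,3-diol would be desymmetrised by a lipase, protected and oxidised to the aldehyde (2S,4E)-5-(3,4-dimethoxyphenyl)-2-({[2-(trimethylsilyl)ethoxy]methoxy}methyl)pent-4-enal A4. An aryl Grignard reagent carrying the 4-methoxyphenyl group would then add under chelation control to give (1S,2S)-2-[(E)-3-(3,4-dimethoxyphenyl)prop-2-en-1-yl]-1-(4-methoxyphenyl)-3-{[2-(trimethylsilyl)ethoxy]methoxy}propan-1-ol A3. Removal of the acetal would converge on diol 14.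
- Merits: the E styrene is installed early by simple alkylation. No photochemistry, pressure or precious-metal catalyst is needed, and the enzymatic step is scalable.
- Weak points: A4 is an α-branched, β-alkoxy aldehyde that can epimerise or eliminate. 1,3-Chelation competes with other chelates offered by the two acetal oxygens, so the diastereoselectivity of aryl addition to such aldehydes is often moderate. The protecting-group traffic (acetate on, acetal on, acetate off, oxidation, acetal off) makes the sequence to 14 about two steps longer. The final acetal cleavage brings Lewis acid or hot fluoride to the benzylic alcohol.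
- Comparison: in robustness of the individual operations and in cost this road is at least equal. The chosen plan relays from a configurationally stable carbinol instead of a labile aldehyde and needs no protecting group before the final acylation.

**Alternative 3:** The cut is the methine–allylic CH2 bond, made by a sigmatropic shift. The ester 1-(3,4-dimethoxyphenyl)prop-2-en-1-yl (3S)-3-hydroxy-3-(4-methoxyphenyl)propanoate A6 would be converted into its chelated dianion, O-silylated, and rearranged through a chair (Ireland–Claisen) to (2R,3S)-2-[(E)-3-(3,4-dimethoxyphenyl)prop-2-en-1-yl]-3-hydroxy-3-(4-methoxyphenyl)propanoic acid A5. One reduction would then give diol 14.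
- Merits: the C–C bond, the methine configuration (attack anti to the aryl group on the chelate) and the E styrene are formed in one step. The route is convergent and comparable in length. In bond-forming economy it is better than the chosen plan, which needs a separate olefination.
- Weak points: the 1-arylallyl ester of a dimethoxyarene ionises easily and can undergo a 1,3-acyl shift to the cinnamyl isomer before rearranging. The β-oxido ester enolate is open to retro-aldol cleavage and elimination. The chair links the allylic centre to the enolate face, so the allylic alcohol must also be enantiopure and matched; that means two asymmetric steps instead of one. The carboxylic acid must finally be reduced next to a styrene.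
- Comparison: the chosen plan has a single catalyst-controlled stereocentre with a well-understood relay, no ionisable allylic ester, and an alkene geometry set by a reaction that is inherently E-selective.

Key step: step 4

Assumption: the (2S) antipode of 3-exo-morpholinoisoborneol is taken to direct zinc reagents to the Si face of aromatic aldehydes, so the (2R) antipode is specified for Re-face aryl delivery in step 1. If the sense proves opposite for furan-3-carbaldehyde, the other antipode is used with no other change.

## Route

Step 1
Reactants: 1 furan-3-carbaldehyde; 2 (4-methoxyphenyl)boronic acid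
Product: 4 (R)-(furan-3-yl)(4-methoxyphenyl)methanol, via ethyl(4-methoxyphenyl)zinc 3 (not isolated)
Conditions: 2 (2.4 equiv), ZnEt2 (7 equiv), toluene, 60 °C; then (2R)-(+)-3-exo-morpholinoisoborneol (10 mol%), 1, toluene, 0 °C → 10 °C; aq. NH4Cl
Reagents that add atoms: none
Why: Boron-to-zinc exchange gives the mixed arylethylzinc 3, which transfers its aryl group (faster than ethyl) to the aldehyde within the chiral amino-alkoxide zinc complex; this catalytic asymmetric aryl transfer to aromatic aldehydes should deliver the aryl group to the Re face and so set the (R)-carbinol. The neutral work-up avoids ionisation of the doubly activated carbinol.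

Step 2
Reactants: 4 (R)-(furan-3-yl)(4-methoxyphenyl)methanol
Product: 6 5-hydroxy-4-[(R)-hydroxy(4-methoxyphenyl)methyl]furan-2(5H)-one (mixture of C5 epimers), via furan endoperoxide 5 (not isolated)
Conditions: O2, hν (visible), tetraphenylporphyrin (cat.), iPr2NEt (2 equiv), CH2Cl2, −78 °C; then 0 °C, pH 5 phosphate buffer
Reagents that add atoms: dioxygen, O=O
Why: Singlet oxygen adds across the furan 2,5-positions in a [4+2] cycloaddition, and the hindered amine removes the bridgehead proton remote from the branched substituent (Kornblum–DeLaMare fragmentation), so the carbonyl should form at the unsubstituted side and the hemiacetal next to the carbinol-bearing carbon. The anisole ring is inert to singlet oxygen at this temperature and the carbinol centre is not touched.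

Step 3
Reactants: 6 5-hydroxy-4-[(R)-hydroxy(4-methoxyphenyl)methyl]furan-2(5H)-one
Product: 7 4-[(R)-hydroxy(4-methoxyphenyl)methyl]furan-2(5H)-one
Conditions: NaBH4, THF/MeOH, −20 °C → 0 °C; aq. citric acid to pH 4
Reagents that add atoms: none
Why: The hydroxybutenolide reacts through its ring-opened (Z)-formyl acrylate tautomer, whose aldehyde is reduced; the resulting cis hydroxy acid relactonises on mild acidification, the known conversion of 5-hydroxyfuranones into furanones. Low temperature and a short reaction time guard the vinylogously acidic carbinol hydrogen against base-induced epimerisation.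

Step 4
Reactants: 7 4-[(R)-hydroxy(4-methoxyphenyl)methyl]furan-2(5H)-one
Product: 8 (4S)-4-[(S)-hydroxy(4-methoxyphenyl)methyl]oxolan-2-one
Conditions: [Rh(nbd)(dppb)]BF4 (5 mol%; nbd = norbornadiene, dppb = 1,4-bis(diphenylphosphino)butane), H2 (50 atm), CH2Cl2, 25 °C
Reagents that add atoms: none
Why: Under H2 the precatalyst loses norbornadiene and gives a solvated cationic monovalent rhodium diphosphine fragment that binds 7 through the carbinol oxygen and the ring alkene on the same face; oxidative addition of H2, migratory insertion (hydride to C4, leaving a five-membered alkyl chelate at C3) and reductive elimination then place both hydrogens on that face. The closest known reaction type is the hydroxyl-directed hydrogenation of acyclic allylic alcohols and 2-(hydroxyalkyl)acrylates with this same complex, which gives anti products; 7 is the analogue in which the ester and the geminal substituent are tied together as the lactone. No ring closes in this step. The one new stereocentre, C4, is controlled by the (R)-carbinol: in the chelated conformer the aryl group lies on the side of the C3–H bond and the carbinol hydrogen eclipses the C4–C5 bond (least allylic 1,2-strain against the ring CH2–O), so hydrogen should enter the face that leaves the hydroxyl anti to the C3 methylene in the extended C5–C4–carbinol–aryl chain, which is (4S). The step needs diastereofacial selectivity and must outrun rhodium-hydride isomerisation of the allylic alcohol to the ketone; chelation together with the 1,2-strain bias secures the first, and high hydrogen pressure in a non-coordinating solvent the second. The anisole ring, the lactone and the benzylic C–O bond are inert to this homogeneous catalyst, and no styrene is present yet.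

Step 5
Reactants: 8 (4S)-4-[(S)-hydroxy(4-methoxyphenyl)methyl]oxolan-2-one
Product: 9 (4S)-4-[(S)-hydroxy(4-methoxyphenyl)methyl]oxolan-2-ol (mixture of C2 epimers)
Conditions: iBu2AlH (2.3 equiv), CH2Cl2, −78 °C; aq. KNaC4H4O6 (potassium sodium tartrate)
Reagents that add atoms: none
Why: Partial hydride reduction of a γ-lactone stops at the tetrahedral aluminium acetal at −78 °C and gives the lactol on work-up; one extra equivalent is consumed by the free hydroxyl. Neither stereocentre is touched.

Step 6
Reactants: 10 (3,4-dimethoxyphenyl)methanol
Product: 11 4-(chloromethyl)-1,2-dimethoxybenzene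
Conditions: SOCl2, CH2Cl2, 0 °C → rt
Reagents that add atoms: thionyl chloride, O=S(Cl)Cl
Why: Chlorination of an electron-rich benzylic alcohol through its chlorosulfite is fast and clean.

Step 7
Reactants: 11 4-(chloromethyl)-1,2-dimethoxybenzene
Product: 12 diethyl [(3,4-dimethoxyphenyl)methyl]phosphonate
Conditions: P(OEt)3 (neat, 1.5 equiv), 140 °C
Reagents that add atoms: triethyl phosphite, CCOP(OCC)OCC
Why: Michaelis–Arbuzov reaction: the phosphite displaces the benzylic chloride and the phosphonium salt is dealkylated by chloride.

Step 8
Reactants: 9 (4S)-4-[(S)-hydroxy(4-methoxyphenyl)methyl]oxolan-2-ol; 12 diethyl [(3,4-dimethoxyphenyl)methyl]phosphonate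
Product: 14 (1S,2S)-2-[(E)-3-(3,4-dimethoxyphenyl)prop-2-en-1-yl]-1-(4-methoxyphenyl)propane-1,3-diol, via open-chain hydroxy aldehyde 13 (not isolated)
Conditions: 12 (3.3 equiv), KOtBu (3.3 equiv), THF, 0 °C; then 9, 0 °C → rt; aq. NH4Cl
Reagents that add atoms: none
Why: Horner–Wadsworth–Emmons olefination of a lactol through its ring-opened aldehyde 13: two equivalents of the phosphonate anion deprotonate the two hydroxyls and the third adds to the aldehyde, and the aryl-stabilised adduct eliminates diethyl phosphate to give the E styrene. The aldehyde has no leaving group at its β-carbon and no β-hydroxyl, so neither elimination nor retro-aldol cleavage can compete, and the ring oxygen is released as the primary alcohol.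

Step 9
Reactants: 15 (E)-but-2-enal
Product: 16 (Z)-2-iodobut-2-enal
Conditions: I2, K2CO3, DMAP (20 mol%), THF/H2O (1:1), rt
Reagents that add atoms: iodine, II
Why: α-Iodination of an enal by conjugate addition of the amine catalyst, iodination of the resulting enolate and elimination of the catalyst; the reversible sequence should settle on the isomer with methyl trans to formyl, which is Z by the priority rules.

Step 10
Reactants: 16 (Z)-2-iodobut-2-enal
Product: 17 (Z)-2-iodobut-2-en-1-ol
Conditions: NaBH4, MeOH, 0 °C
Reagents that add atoms: none
Why: Borohydride 1,2-reduction of the aldehyde; the alkenyl iodide and the alkene geometry are not affected.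

Step 11
Reactants: 17 (Z)-2-iodobut-2-en-1-ol
Product: 18 tert-butyl{[(Z)-2-iodobut-2-en-1-yl]oxy}dimethylsilane
Conditions: TBSCl, imidazole, CH2Cl2, 0 °C → rt
Reagents that add atoms: tert-butyl(chloro)dimethylsilane, CC(C)(C)[Si](C)(C)Cl
Why: Standard silylation of a primary allylic alcohol; the silyl ether survives organolithium chemistry and is later removed by fluoride.

Step 12
Reactants: 18 tert-butyl{[(Z)-2-iodobut-2-en-1-yl]oxy}dimethylsilane
Product: 20 (Z)-2-({[tert-butyl(dimethyl)silyl]oxy}methyl)but-2-enoic acid, via alkenyllithium 19 (not isolated)
Conditions: t-BuLi (2.1 equiv), Et2O, −78 °C; CO2, −78 °C → 0 °C; cold 1 M HCl to pH 3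
Reagents that add atoms: carbon dioxide, O=C=O
Why: Iodine–lithium exchange at an alkenyl iodide and carboxylation of the alkenyllithium both proceed with retention at −78 °C, so the carboxyl group takes the place of iodine cis to the methyl group and gives the Z acid.

Step 13
Reactants: 14 (1S,2S)-2-[(E)-3-(3,4-dimethoxyphenyl)prop-2-en-1-yl]-1-(4-methoxyphenyl)propane-1,3-diol; 20 (Z)-2-({[tert-butyl(dimethyl)silyl]oxy}methyl)but-2-enoic acid
Product: 21 (2S,3S)-2-[(E)-3-(3,4-dimethoxyphenyl)prop-2-en-1-yl]-3-hydroxy-3-(4-methoxyphenyl)propyl (Z)-2-({[tert-butyl(dimethyl)silyl]oxy}methyl)but-2-enoate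
Conditions: 20 (1.1 equiv), EDC·HCl (1.2 equiv), DMAP (10 mol%), CH2Cl2, −20 °C → 0 °C
Reagents that add atoms: none
Why: Steglich esterification with a carbodiimide: the unhindered primary hydroxyl should be acylated much faster than the benzylic secondary one by this α-branched acyl donor. Low temperature, a small charge of DMAP and rapid capture by the primary alcohol limit both double acylation and isomerisation of the Z acid.

Step 14
Reactants: 21 (2S,3S)-2-[(E)-3-(3,4-dimethoxyphenyl)prop-2-en-1-yl]-3-hydroxy-3-(4-methoxyphenyl)propyl (Z)-2-({[tert-butyl(dimethyl)silyl]oxy}methyl)but-2-enoate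
Product: 22 (2S,3S)-2-[(E)-3-(3,4-dimethoxyphenyl)prop-2-en-1-yl]-3-hydroxy-3-(4-methoxyphenyl)propyl (Z)-2-(hydroxymethyl)but-2-enoate
Conditions: TBAF, AcOH (1:1), THF, 0 °C → rt
Reagents that add atoms: none
Why: Fluoride cleavage of a primary silyl ether; the acetic acid buffer protonates the alkoxide as it forms, which should prevent 1,3-acyl migration to the benzylic hydroxyl, and the near-neutral medium spares the 4-methoxybenzylic alcohol, the styrene and both alkene geometries.

## Compound list

1 | furan-3-carbaldehyde | O=Cc1ccoc1 | starting material
2 | (4-methoxyphenyl)boronic acid | COc1ccc(B(O)O)cc1 | starting material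
3 | ethyl(4-methoxyphenyl)zinc (not isolated) | CC[Zn]c1ccc(OC)cc1 | intermediate
4 | (R)-(furan-3-yl)(4-methoxyphenyl)methanol | c1cc(co1)[C@H](O)c1ccc(OC)cc1 | intermediate
5 | (R)-(4-methoxyphenyl)(2,3,7-trioxabicyclo[2.2.1]hept-5-en-5-yl)methanol (furan endoperoxide, bridgehead configuration undefined, not isolated) | C1(=CC2OOC1O2)[C@H](O)c1ccc(OC)cc1 | intermediate
6 | 5-hydroxy-4-[(R)-hydroxy(4-methoxyphenyl)methyl]furan-2(5H)-one (both C5 epimers) | O=C1OC(O)C(=C1)[C@H](O)c1ccc(OC)cc1 | intermediate
7 | 4-[(R)-hydroxy(4-methoxyphenyl)methyl]furan-2(5H)-one | O=C1OCC(=C1)[C@H](O)c1ccc(OC)cc1 | intermediate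
8 | (4S)-4-[(S)-hydroxy(4-methoxyphenyl)methyl]oxolan-2-one | O=C1OC[C@H](C1)[C@H](O)c1ccc(OC)cc1 | intermediate
9 | (4S)-4-[(S)-hydroxy(4-methoxyphenyl)methyl]oxolan-2-ol (both C2 epimers) | OC1OC[C@H](C1)[C@H](O)c1ccc(OC)cc1 | intermediate
10 | (3,4-dimethoxyphenyl)methanol (veratryl alcohol) | COc1ccc(CO)cc1OC | starting material
11 | 4-(chloromethyl)-1,2-dimethoxybenzene | COc1ccc(CCl)cc1OC | intermediate
12 | diethyl [(3,4-dimethoxyphenyl)methyl]phosphonate | CCOP(=O)(Cc1ccc(OC)c(OC)c1)OCC | intermediate
13 | (3S,4S)-4-hydroxy-3-(hydroxymethyl)-4-(4-methoxyphenyl)butanal (not isolated) | OC[C@H](CC=O)[C@H](O)c1ccc(OC)cc1 | intermediate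
14 | (1S,2S)-2-[(E)-3-(3,4-dimethoxyphenyl)prop-2-en-1-yl]-1-(4-methoxyphenyl)propane-1,3-diol | OC[C@H](C/C=C/c1ccc(OC)c(OC)c1)[C@H](O)c1ccc(OC)cc1 | intermediate
15 | (E)-but-2-enal (crotonaldehyde) | C/C=C/C=O | starting material
16 | (Z)-2-iodobut-2-enal | C/C=C(/C=O)I | intermediate
17 | (Z)-2-iodobut-2-en-1-ol | C/C=C(/CO)I | intermediate
18 | tert-butyl{[(Z)-2-iodobut-2-en-1-yl]oxy}dimethylsilane | C/C=C(/CO[Si](C)(C)C(C)(C)C)I | intermediate
19 | [(E)-1-{[tert-butyl(dimethyl)silyl]oxy}but-2-en-2-yl]lithium (not isolated) | C/C=C(/CO[Si](C)(C)C(C)(C)C)[Li] | intermediate
20 | (Z)-2-({[tert-butyl(dimethyl)silyl]oxy}methyl)but-2-enoic acid | C/C=C(/CO[Si](C)(C)C(C)(C)C)C(=O)O | intermediate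
21 | (2S,3S)-2-[(E)-3-(3,4-dimethoxyphenyl)prop-2-en-1-yl]-3-hydroxy-3-(4-methoxyphenyl)propyl (Z)-2-({[tert-butyl(dimethyl)silyl]oxy}methyl)but-2-enoate | C/C=C(/CO[Si](C)(C)C(C)(C)C)C(=O)OC[C@H](C/C=C/c1ccc(OC)c(OC)c1)[C@H](O)c1ccc(OC)cc1 | intermediate
22 | (2S,3S)-2-[(E)-3-(3,4-dimethoxyphenyl)prop-2-en-1-yl]-3-hydroxy-3-(4-methoxyphenyl)propyl (Z)-2-(hydroxymethyl)but-2-enoate | C/C=C(/CO)C(=O)OC[C@H](C/C=C/c1ccc(OC)c(OC)c1)[C@H](O)c1ccc(OC)cc1 | target

## Step count and risks

Total step count: 14. Longest linear sequence: 8 steps (steps 1, 2, 3, 4, 5, 8, 13 and 14, from furan-3-carbaldehyde). The enantiomeric purity is set in step 1 and is only carried forward; no later step upgrades it.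

**Step 4 (key step).** The most likely failure is insufficient facial discrimination: the ring CH2 is a smaller 1,2-strain partner than an acyclic ester group, and the five-membered ring opens the exocyclic angle. The second risk is isomerisation of the allylic alcohol to the ketone through a rhodium hydride, which would erase the carbinol centre. Within the plan, the pressure would be raised and an enantiopure diphosphine matched to the (R)-carbinol would replace dppb.

The fallback changes from substrate direction to reagent control. It sets out from 7, which is silylated (TBSCl, imidazole, DMF) to 4-[(R)-{[tert-butyl(dimethyl)silyl]oxy}(4-methoxyphenyl)methyl]furan-2(5H)-one F1. F1 is then subjected to catalytic asymmetric copper hydride 1,4-reduction, a reaction established for β-substituted butenolides (CuCl2·2H2O, NaOtBu, the matched antipode of p-tol-BINAP, polymethylhydrosiloxane, toluene/iPrOH). This should give (4S)-4-[(S)-{[tert-butyl(dimethyl)silyl]oxy}(4-methoxyphenyl)methyl]oxolan-2-one F2. Buffered fluoride (HF·pyridine in pyridine/THF) then removes the silyl group and the route is rejoined at 8.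

**Step 8.** The olefination may stall because too little open-chain aldehyde 13 is present at equilibrium, or the aldehyde may be consumed by enolisation and aldol condensation under the strongly basic conditions. The fallback sets out from 9. Wittig methylenation, the classical lactol opening (Ph3P=CH2 from methyltriphenylphosphonium bromide and KOtBu, THF), should give (1S,2S)-1-(4-methoxyphenyl)-2-(prop-2-en-1-yl)propane-1,3-diol F3. Cross-metathesis of F3 with commercial 3,4-dimethoxystyrene (C=Cc1ccc(OC)c(OC)c1), using the second-generation Hoveyda–Grubbs catalyst RuCl2(H2IMes)(=CH-C6H4-2-OiPr) in CH2Cl2 at 40 °C, installs the E styrene and returns to the route at 14.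

**Step 13.** The risks are Z-to-E isomerisation of the acyl unit, by reversible conjugate addition of the nucleophilic catalyst to the activated acid, and over-acylation at the benzylic hydroxyl. The fallback activates the alcohol instead of the acid: a Mitsunobu esterification of 14 with 20 (PPh3, DIAD, THF, 0 °C). The carboxylate displaces the primary oxyphosphonium ion, the acid is never turned into an acyl donor, and primary carbinols react far faster than secondary ones. It sets out from 14 and 20 and comes back at 21 without any new compound.

**Step 2.** The base-induced fragmentation of 5 may lose regiocontrol and place the carbonyl next to the substituent, or the doubly activated carbinol of 4 may ionise before the furan is oxidised. The fallback uses silicon to fix the regiochemistry and sets out from 1. The aldehyde is masked in situ as its lithium morpholide adduct, lithiated at C5 with s-BuLi and quenched with Me3SiCl to give 5-(trimethylsilyl)furan-3-carbaldehyde F4. The aryl transfer of step 1 applied to F4 should give (R)-(4-methoxyphenyl)[5-(trimethylsilyl)furan-3-yl]methanol F5. Photooxygenation of F5 without amine (O2, hν, tetraphenylporphyrin, CH2Cl2, −78 °C) places the carbonyl at the silylated carbon through silyl migration to oxygen. Aqueous work-up then rejoins the route at 6.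

**Step 12.** The alkenyllithium 19 carries a silyloxy group on the adjacent carbon. If the temperature rises it may decompose by elimination or by oxygen-to-carbon silyl migration, or lose its geometry before carboxylation. The fallback sets out from 18. Palladium-catalysed methoxycarbonylation (PdCl2(PPh3)2, CO at 1 atm, MeOH, Et3N, DMF, 60 °C) proceeds with retention at the alkenyl carbon and should give methyl (Z)-2-({[tert-butyl(dimethyl)silyl]oxy}methyl)but-2-enoate F6. Saponification (LiOH, THF/H2O, rt) returns to the route at 20.

## Further compounds

F1 | step 4 | 4-[(R)-{[tert-butyl(dimethyl)silyl]oxy}(4-methoxyphenyl)methyl]furan-2(5H)-one | O=C1OCC(=C1)[C@H](O[Si](C)(C)C(C)(C)C)c1ccc(OC)cc1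
F2 | step 4 | (4S)-4-[(S)-{[tert-butyl(dimethyl)silyl]oxy}(4-methoxyphenyl)methyl]oxolan-2-one | O=C1OC[C@H](C1)[C@H](O[Si](C)(C)C(C)(C)C)c1ccc(OC)cc1
F3 | step 8 | (1S,2S)-1-(4-methoxyphenyl)-2-(prop-2-en-1-yl)propane-1,3-diol | OC[C@H](CC=C)[C@H](O)c1ccc(OC)cc1
F0 | step 13 | none | none
F4 | step 2 | 5-(trimethylsilyl)furan-3-carbaldehyde | O=Cc1coc(c1)[Si](C)(C)C
F5 | step 2 | (R)-(4-methoxyphenyl)[5-(trimethylsilyl)furan-3-yl]methanol | C[Si](C)(C)c1cc(co1)[C@H](O)c1ccc(OC)cc1
F6 | step 12 | methyl (Z)-2-({[tert-butyl(dimethyl)silyl]oxy}methyl)but-2-enoate | C/C=C(/CO[Si](C)(C)C(C)(C)C)C(=O)OC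
A1 | alternative 1 | (4S,5S)-4-(4-methoxyphenyl)-5-(prop-2-en-1-yl)-1,3-dioxane | C1OC[C@H](CC=C)[C@H](O1)c1ccc(OC)cc1
A2 | alternative 1 | 1-methoxy-4-[(1E)-penta-1,4-dien-1-yl]benzene | C=CC/C=C/c1ccc(OC)cc1
A3 | alternative 2 | (1S,2S)-2-[(E)-3-(3,4-dimethoxyphenyl)prop-2-en-1-yl]-1-(4-methoxyphenyl)-3-{[2-(trimethylsilyl)ethoxy]methoxy}propan-1-ol | C[Si](C)(C)CCOCOC[C@H](C/C=C/c1ccc(OC)c(OC)c1)[C@H](O)c1ccc(OC)cc1
A4 | alternative 2 | (2S,4E)-5-(3,4-dimethoxyphenyl)-2-({[2-(trimethylsilyl)ethoxy]methoxy}methyl)pent-4-enal | C[Si](C)(C)CCOCOC[C@H](C/C=C/c1ccc(OC)c(OC)c1)C=O
A5 | alternative 3 | (2R,3S)-2-[(E)-3-(3,4-dimethoxyphenyl)prop-2-en-1-yl]-3-hydroxy-3-(4-methoxyphenyl)propanoic acid | OC(=O)[C@H](C/C=C/c1ccc(OC)c(OC)c1)[C@H](O)c1ccc(OC)cc1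
A6 | alternative 3 | 1-(3,4-dimethoxyphenyl)prop-2-en-1-yl (3S)-3-hydroxy-3-(4-methoxyphenyl)propanoate (allylic centre to be matched) | C=CC(OC(=O)C[C@H](O)c1ccc(OC)cc1)c1ccc(OC)c(OC)c1
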